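**Retrosynthetic overview**
- The strategy rests on the segment C1–C2–C3 of the tridecane chain. C1 is the benzylic CH2 on the 3,5-dioxygenated benzene ring, C2 is the acetoxy-bearing stereocentre, and C3 is the first chain methylene. This aryl–CH2–CH(O)–CH2 array is read as aryl electrophile + two-carbon vinyl unit + primary alkylboron, with boron holding the place of the C2 oxygen.
- Late disconnections are the phenol O–benzyl bond, the C8 ketone (carried as a dioxolane), and C2–OAc back to C2–OH back to C2–B(pin) with retention. The bonds aryl–C1 and C2–C3 are then cut together in one palladium-catalysed conjunctive coupling.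
- The alkylboronate comes from 6-bromohexanoyl chloride and pentylzinc bromide by ketalisation and copper-catalysed borylation. The aryl triflate comes from 5-methoxyresorcinol by monobenzylation and triflation. Vinyllithium comes from tetravinyltin by tin–lithium exchange.
- No ring of the target is built, since the benzene ring is bought. The only ring made is the temporary 1,3-dioxolane, closed in step 2 and opened in step 10.

Key step: step 7

Remark on the chemistry: both antipodes of the ferrocenyl bisphosphine of step 7 are sold. The sense of induction is checked on the first run by chiral HPLC and MTPA ester analysis of alcohol 14. The route is written for the antipode that gives (R)-13.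

**Step 1**
Reactants: 1 6-bromohexanoyl chloride; 2 pentylzinc bromide (solution in THF)
Product: 3 1-bromoundecan-6-one
Conditions: Pd(PPh3)4 (2 mol%), THF, 0 °C → rt
Reagents that add atoms: none
Why: In this Negishi-type acylation the acyl chloride adds to zerovalent palladium far faster than the primary C–Br bond does, and the mild alkylzinc halide transfers pentyl to the acylpalladium species without adding to the ketone formed, so the reaction should stop at the bromo ketone.

**Step 2**
Reactants: 3 1-bromoundecan-6-one
Product: 4 2-(5-bromopentyl)-2-pentyl-1,3-dioxolane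
Conditions: HOCH2CH2OH (3 equiv), p-TsOH·H2O (cat.), toluene, Dean–Stark trap, reflux
Reagents that add atoms: ethylene glycol, OCCO
Why: Acid-catalysed ketalisation with azeotropic removal of water should carry an unhindered dialkyl ketone fully to its dioxolane, which masks the carbonyl group against the vinyllithium of step 7 and leaves the primary bromide untouched.

**Step 3**
Reactants: 4 2-(5-bromopentyl)-2-pentyl-1,3-dioxolane; 5 bis(pinacolato)diboron
Product: 6 4,4,5,5-tetramethyl-2-[5-(2-pentyl-1,3-dioxolan-2-yl)pentyl]-1,3,2-dioxaborolane
Conditions: CuI (10 mol%), PPh3 (13 mol%), LiOMe (2 equiv), DMF, rt; chromatography on silica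
Reagents that add atoms: none
Why: In this copper-catalysed borylation of an unactivated primary alkyl bromide, methoxide activates the diboron to a boryl-copper species that displaces bromide at room temperature without harm to the dioxolane, and chromatography removes the halide salts that would slow step 7.

**Step 4**
Reactants: 7 5-methoxyresorcinol (2 equiv)
Product: 8 3-(benzyloxy)-5-methoxyphenol
Conditions: BnBr (1 equiv), K2CO3 (1 equiv), acetone, reflux
Reagents that add atoms: benzyl bromide, BrCc1ccccc1
Why: This Williamson ether synthesis acts on two equivalent hydroxyl groups and is only statistically selective, so an excess of the diol and a single equivalent of base are used to hold back the second benzylation, and the diol, mono-ether and di-ether differ enough in polarity to be separated with recovery of 7.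

**Step 5**
Reactants: 8 3-(benzyloxy)-5-methoxyphenol
Product: 9 3-(benzyloxy)-5-methoxyphenyl trifluoromethanesulfonate
Conditions: Tf2O (1.2 equiv), pyridine (2 equiv), CH2Cl2, 0 °C
Reagents that add atoms: trifluoromethanesulfonic anhydride, O=S(=O)(OS(=O)(=O)C(F)(F)F)C(F)(F)F
Why: O-Sulfonylation of a phenol with triflic anhydride and pyridine is fast and general at 0 °C and leaves both aryl ethers alone.

**Step 6**
Reactants: 10 tetravinyltin
Product: 11 vinyllithium (kept as a titrated solution in Et2O)
Conditions: n-BuLi (4 equiv, hexanes), pentane, 0 °C → rt, argon; solid washed with pentane, dissolved in Et2O, titrated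
Reagents that add atoms: n-butyllithium, [Li]CCCC
Why: Tin–lithium exchange favours the sp2 carbanion over butyl, and vinyllithium precipitates from pentane, which drives the exchange and lets the tin species be washed away to give the halide-free and tin-free reagent that step 7 requires.

**Step 7**
Reactants: 6 4,4,5,5-tetramethyl-2-[5-(2-pentyl-1,3-dioxolan-2-yl)pentyl]-1,3,2-dioxaborolane; 11 vinyllithium; 9 3-(benzyloxy)-5-methoxyphenyl trifluoromethanesulfonate
Product: 13 2-[(2R)-1-[3-(benzyloxy)-5-methoxyphenyl]-7-(2-pentyl-1,3-dioxolan-2-yl)heptan-2-yl]-4,4,5,5-tetramethyl-1,3,2-dioxaborolane, via lithium vinylboron ate complex 12 (not isolated)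
Conditions: 6, 11 (1.0 equiv), Et2O, 0 °C → rt, evaporate; then Pd(OAc)2 (2 mol%), 1,1'-bis[bis(4-methoxy-3,5-dimethylphenyl)phosphino]-2,2'-bis[α-(dimethylamino)benzyl]ferrocene (MandyPhos, 2.4 mol%), 9 (1.1 equiv), THF, 60 °C; chromatography on silica
Reagents that add atoms: none
Why: Vinyllithium fills the empty orbital on the boron of 6 to give the four-coordinate ate complex 12, while Pd(OAc)2 is reduced in the flask to zerovalent palladium, which inserts into the C–OTf bond of 9 to give a cationic divalent arylpalladium bisphosphine complex whose non-coordinating triflate leaves a site open for the vinyl π bond of 12. This π-activation sets off a 1,2-metallate shift in which the primary alkyl group moves from boron to the boron-bearing carbon (bond C2–C3) anti to palladium while the terminal carbon becomes bound to palladium, and reductive elimination then forms the aryl–C1 bond and returns zerovalent palladium. This is the known palladium-catalysed enantioselective conjunctive cross-coupling of vinylboron ate complexes with aryl triflates, for which primary alkyl pinacol boronates are established migrating groups, and it closes no ring. The one new stereocentre, C2, is set under catalyst control, because the twofold-symmetric chiral bisphosphine decides which face of the vinyl group is bound to palladium when the shift takes place, and the ligand antipode is chosen to give (R). Regiochemistry follows from the mechanism (aryl to the terminal carbon, alkyl to the boron-bearing carbon), whereas the preference over direct vinyl transfer to palladium and over β-hydride elimination depends on the wide-bite-angle ligand and on the absence of halide, which the triflate electrophile and the halide-free 6 and 11 secure. The dioxolane and the benzyl ether remove every acidic or electrophilic site, and exactly one equivalent of vinyllithium is used so that none is left to attack the sulfonate of 9.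

**Step 8**
Reactants: 13 secondary (R)-pinacol boronate
Product: 14 (2R)-1-[3-(benzyloxy)-5-methoxyphenyl]-7-(2-pentyl-1,3-dioxolan-2-yl)heptan-2-ol
Conditions: 30% H2O2, 3 M aq. NaOH, THF, 0 °C → rt
Reagents that add atoms: hydrogen peroxide, OO
Why: In this standard boronate oxidation hydroperoxide adds to boron and the secondary alkyl group migrates from boron to oxygen with retention, so (R)-13 should give (R)-14, and the ketal and both ethers are stable to aqueous base.

**Step 9**
Reactants: 14 (R)-alcohol
Product: 15 (2R)-1-[3-(benzyloxy)-5-methoxyphenyl]-7-(2-pentyl-1,3-dioxolan-2-yl)heptan-2-yl acetate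
Conditions: Ac2O (2 equiv), DMAP (cat.), pyridine, rt
Reagents that add atoms: acetic anhydride, CC(=O)OC(C)=O
Why: DMAP-catalysed acylation of an unhindered secondary alcohol takes place at oxygen only, so the C2–O bond and the configuration are kept.

**Step 10**
Reactants: 15 ketal acetate
Product: 16 (2R)-1-[3-(benzyloxy)-5-methoxyphenyl]-8-oxotridecan-2-yl acetate
Conditions: 1 M aq. HCl, THF, rt
Reagents that add atoms: water, O
Why: Acid-catalysed ketal hydrolysis of a dialkyl dioxolane runs through an oxocarbenium ion in dilute acid at room temperature much faster than a secondary acetate is hydrolysed, and the stereocentre lies five methylene groups from the new ketone and cannot epimerise.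

**Step 11**
Reactants: 16 benzyl ether
Product: 17 (2R)-1-(3-hydroxy-5-methoxyphenyl)-8-oxotridecan-2-yl acetate (target, CNP0302149.1)
Conditions: H2 (1 atm), 10% Pd/C, EtOAc, rt
Reagents that add atoms: none
Why: Catalytic hydrogenolysis cleaves the aryl benzyl ether, while the aliphatic ketone, the aryl methyl ether and the acetate (homobenzylic, not benzylic, so its C–O bond is not activated) are inert to Pd/C under one atmosphere of hydrogen.

**Compound list**

| No. | Name | SMILES | Role |
|---|---|---|---|
| 1 | 6-bromohexanoyl chloride | O=C(Cl)CCCCCBr | starting material |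
| 2 | pentylzinc bromide | CCCCC[Zn]Br | starting material |
| 3 | 1-bromoundecan-6-one | CCCCCC(=O)CCCCCBr | intermediate |
| 4 | 2-(5-bromopentyl)-2-pentyl-1,3-dioxolane | CCCCCC1(CCCCCBr)OCCO1 | intermediate |
| 5 | bis(pinacolato)diboron | CC1(C)OB(OC1(C)C)B1OC(C)(C)C(C)(C)O1 | starting material |
| 6 | 4,4,5,5-tetramethyl-2-[5-(2-pentyl-1,3-dioxolan-2-yl)pentyl]-1,3,2-dioxaborolane | CCCCCC1(CCCCCB2OC(C)(C)C(C)(C)O2)OCCO1 | intermediate |
| 7 | 5-methoxyresorcinol | COc1cc(O)cc(O)c1 | starting material |
| 8 | 3-(benzyloxy)-5-methoxyphenol | COc1cc(O)cc(OCc2ccccc2)c1 | intermediate |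
| 9 | 3-(benzyloxy)-5-methoxyphenyl trifluoromethanesulfonate | COc1cc(OCc2ccccc2)cc(OS(=O)(=O)C(F)(F)F)c1 | intermediate |
| 10 | tetravinyltin | C=C[Sn](C=C)(C=C)C=C | starting material |
| 11 | vinyllithium | [Li]C=C | intermediate |
| 12 | lithium 2-ethenyl-4,4,5,5-tetramethyl-2-[5-(2-pentyl-1,3-dioxolan-2-yl)pentyl]-1,3,2-dioxaborolan-2-uide (vinylboron ate complex, not isolated) | [Li+].C=C[B-]1(CCCCCC2(CCCCC)OCCO2)OC(C)(C)C(C)(C)O1 | intermediate |
| 13 | 2-[(2R)-1-[3-(benzyloxy)-5-methoxyphenyl]-7-(2-pentyl-1,3-dioxolan-2-yl)heptan-2-yl]-4,4,5,5-tetramethyl-1,3,2-dioxaborolane | CCCCCC1(CCCCC[C@H](Cc2cc(OCc3ccccc3)cc(OC)c2)B2OC(C)(C)C(C)(C)O2)OCCO1 | intermediate |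
| 14 | (2R)-1-[3-(benzyloxy)-5-methoxyphenyl]-7-(2-pentyl-1,3-dioxolan-2-yl)heptan-2-ol | CCCCCC1(CCCCC[C@H](Cc2cc(OCc3ccccc3)cc(OC)c2)O)OCCO1 | intermediate |
| 15 | (2R)-1-[3-(benzyloxy)-5-methoxyphenyl]-7-(2-pentyl-1,3-dioxolan-2-yl)heptan-2-yl acetate | CCCCCC1(CCCCC[C@H](Cc2cc(OCc3ccccc3)cc(OC)c2)OC(C)=O)OCCO1 | intermediate |
| 16 | (2R)-1-[3-(benzyloxy)-5-methoxyphenyl]-8-oxotridecan-2-yl acetate | CCCCCC(=O)CCCCC[C@H](Cc1cc(OCc2ccccc2)cc(OC)c1)OC(C)=O | intermediate |
| 17 | (2R)-1-(3-hydroxy-5-methoxyphenyl)-8-oxotridecan-2-yl acetate | CCCCCC(=O)CCCCC[C@H](Cc1cc(O)cc(OC)c1)OC(C)=O | target |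

**Total step count:** 11
**Longest linear sequence:** 8 steps (1, 2, 3, 7, 8, 9, 10, 11)

**Steps most likely to fail**

Step 7. The vinyl group may pass from boron to palladium before the metallate shift. The catalyst may be slowed by traces of halide or copper carried in with 6. Facial discrimination may also be weak for this long, flexible migrating chain. The fallback sets out from 6 and comes back at 14, and it takes the stereocentre from a resolved terminal epoxide instead of from a catalytic C–C bond formation.
- Ate complex 12 is made from 6 and 11 as before, but is treated in THF at −78 °C with I2 and then NaOMe in MeOH (Zweifel olefination). This gives 2-(hept-6-en-1-yl)-2-pentyl-1,3-dioxolane F1.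
- Epoxidation with mCPBA and NaHCO3 in CH2Cl2 gives racemic 2-[5-(oxiran-2-yl)pentyl]-2-pentyl-1,3-dioxolane F2.
- Hydrolytic kinetic resolution uses 0.55 equiv of water and (R,R)-N,N'-bis(3,5-di-tert-butylsalicylidene)cyclohexane-1,2-diaminatocobalt acetate, (salen)Co(OAc). This antipode consumes the (S)-epoxide faster and should leave 2-{5-[(2R)-oxiran-2-yl]pentyl}-2-pentyl-1,3-dioxolane F3.
- Separately, bought 3-bromo-5-methoxyphenol F4 is benzylated (BnBr, K2CO3, acetone) to 1-(benzyloxy)-3-bromo-5-methoxybenzene F5. Mg in THF turns this into [3-(benzyloxy)-5-methoxyphenyl]magnesium bromide F6.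
- Under CuI catalysis in THF at −30 °C, F6 opens F3 at its unsubstituted carbon. The stereocentre is not touched, so alcohol 14 results.

Step 6. The tin–lithium exchange may stay incomplete, vinyl-tin species may be carried over and undergo tin-to-palladium vinyl transfer in step 7, and titre may be lost while the pyrophoric solid is handled. The fallback sets out from 4 and comes back at 13. It builds the ate complex with the roles reversed, so neither vinyllithium nor step 3 is needed.
- Bromide 4 is converted with Mg turnings in THF into [5-(2-pentyl-1,3-dioxolan-2-yl)pentyl]magnesium bromide F7.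
- F7 is added to bought vinylboronic acid pinacol ester F8 in the presence of NaOTf, which helps ate formation and takes bromide out of solution. This gives the bromomagnesium vinylboron ate complex F9.
- F9 is coupled in the same flask with 9 under Pd(OAc)2 and the same bisphosphine in THF to give 13.

Step 4. Over-alkylation of the second hydroxyl group and some C-benzylation of the electron-rich ring may erode the supply of the mono-ether. The fallback sets out from 7 and comes back at 8. It replaces statistical mono-alkylation by exhaustive alkylation followed by a self-limiting cleavage.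
- Compound 7 is fully benzylated (BnBr 2.5 equiv, K2CO3, DMF) to 1,3-bis(benzyloxy)-5-methoxybenzene F10.
- F10 is heated with NaSEt (1.3 equiv) in DMF. The thiolate attacks the benzylic carbon, a better SN2 site than the methyl carbon.
- The phenoxide formed makes the remaining aryloxide a much poorer leaving group, so cleavage should stop after one benzyl group. Acidic work-up then gives 8.

**Further compounds**
F1 | step 7 | 2-(hept-6-en-1-yl)-2-pentyl-1,3-dioxolane | CCCCCC1(CCCCCC=C)OCCO1
F2 | step 7 | racemic 2-[5-(oxiran-2-yl)pentyl]-2-pentyl-1,3-dioxolane | CCCCCC1(CCCCCC2CO2)OCCO1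
F3 | step 7 | 2-{5-[(2R)-oxiran-2-yl]pentyl}-2-pentyl-1,3-dioxolane | CCCCCC1(CCCCC[C@@H]2CO2)OCCO1
F4 | step 7 | 3-bromo-5-methoxyphenol (bought) | COc1cc(O)cc(Br)c1
F5 | step 7 | 1-(benzyloxy)-3-bromo-5-methoxybenzene | COc1cc(Br)cc(OCc2ccccc2)c1
F6 | step 7 | [3-(benzyloxy)-5-methoxyphenyl]magnesium bromide | COc1cc([Mg]Br)cc(OCc2ccccc2)c1
F7 | step 6 | [5-(2-pentyl-1,3-dioxolan-2-yl)pentyl]magnesium bromide | CCCCCC1(CCCCC[Mg]Br)OCCO1
F8 | step 6 | vinylboronic acid pinacol ester (bought) | C=CB1OC(C)(C)C(C)(C)O1
F9 | step 6 | bromomagnesium vinylboron ate complex | [Mg+]Br.C=C[B-]1(CCCCCC2(CCCCC)OCCO2)OC(C)(C)C(C)(C)O1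
F10 | step 4 | 1,3-bis(benzyloxy)-5-methoxybenzene | COc1cc(OCc2ccccc2)cc(OCc2ccccc2)c1
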